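**Retrosynthetic overview**
- The target, 2,3-dibromo-6-(2,4-dibromophenoxy)phenol, is achiral; both benzene rings are bought and no ring is formed.
- C–OH ⇒ C–CHO: the phenol comes from 2,3-dibromo-6-(2,4-dibromophenoxy)benzaldehyde by Baeyer–Villiger oxidation and formate cleavage.
- Diaryl ether C–O ⇒ SNAr of 2,4-dibromophenol on 2,3-dibromo-6-fluorobenzaldehyde, where the ortho-CHO activates C–F.
- CHO ⇒ ortho-lithiation/formylation of 1,2-dibromo-4-fluorobenzene at the C–H between F and Br.
- Order: ring A (the future phenol ring) is functionalised first, ring B (2,4-dibromophenyl) is attached second, and the phenol oxygen is installed last.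

Assumption: the target has no stereocentre, so no stereocontrol is needed; 2,3-dibromo-6-fluorobenzaldehyde is made in step 1 rather than relied on as a catalogue item.

**Step 1**
Reactants: 1 1,2-dibromo-4-fluorobenzene
Product: 4 2,3-dibromo-6-fluorobenzaldehyde, via aryllithium 2 (not isolated), via lithium hemiaminal alkoxide 3 (not isolated)
Conditions: LiN(iPr)2 (lithium diisopropylamide, commercial solution, 1.1 equiv), THF, −78 °C, 45 min; then DMF, −78 → −40 °C; 1 M aq. HCl
Reagents that add atoms: N,N-dimethylformamide (DMF), CN(C)C=O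
Why: Directed ortho-lithiation by the hindered amide base removes the most acidic C–H (flanked by F and Br) without Br/Li exchange at −78 °C, and formylation of the aryllithium with DMF gives the aldehyde after acidic collapse of the hemiaminal alkoxide; no stereocentre is formed.

**Step 2**
Reactants: 4 2,3-dibromo-6-fluorobenzaldehyde; 5 2,4-dibromophenol
Product: 7 2,3-dibromo-6-(2,4-dibromophenoxy)benzaldehyde, via potassium 2,4-dibromophenolate 6 (not isolated)
Conditions: K2CO3 (2 equiv), DMAc, 100 °C, N2
Reagents that add atoms: none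
Why: Nucleophilic aromatic substitution (SNAr) in which the ortho-formyl group stabilises the Meisenheimer adduct and fluoride leaves far faster than the ortho-bromide, so the phenolate replaces only F; no stereocentre is formed.

**Step 3**
Reactants: 7 2,3-dibromo-6-(2,4-dibromophenoxy)benzaldehyde
Product: 9 2,3-dibromo-6-(2,4-dibromophenoxy)phenol, via aryl formate 8 (not isolated)
Conditions: mCPBA (1.6 equiv), CH2Cl2, rt → 40 °C; then MeOH, conc. HCl (cat.), rt
Reagents that add atoms: 3-chloroperoxybenzoic acid (mCPBA), OOC(=O)c1cccc(Cl)c1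
Why: Baeyer–Villiger oxidation, in which the oxygen-substituted aryl group migrates in the Criegee adduct to give the aryl formate, followed by acid-catalysed methanolysis to the free phenol while the aryl bromides and the diaryl ether stay untouched; no stereocentre is formed.

**Compound list**
1 | 1,2-dibromo-4-fluorobenzene | Fc1ccc(Br)c(Br)c1 | starting material
2 | (2,3-dibromo-6-fluorophenyl)lithium | [Li]c1c(F)ccc(Br)c1Br | intermediate
3 | lithium (2,3-dibromo-6-fluorophenyl)(dimethylamino)methanolate (racemic, transient) | [Li+].[O-]C(N(C)C)c1c(F)ccc(Br)c1Br | intermediate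
4 | 2,3-dibromo-6-fluorobenzaldehyde | O=Cc1c(F)ccc(Br)c1Br | intermediate
5 | 2,4-dibromophenol | Oc1ccc(Br)cc1Br | starting material
6 | potassium 2,4-dibromophenolate | [K+].[O-]c1ccc(Br)cc1Br | intermediate
7 | 2,3-dibromo-6-(2,4-dibromophenoxy)benzaldehyde | O=Cc1c(Oc2ccc(Br)cc2Br)ccc(Br)c1Br | intermediate
8 | 2,3-dibromo-6-(2,4-dibromophenoxy)phenyl formate | O=COc1c(Oc2ccc(Br)cc2Br)ccc(Br)c1Br | intermediate
9 | 2,3-dibromo-6-(2,4-dibromophenoxy)phenol | Oc1c(Oc2ccc(Br)cc2Br)ccc(Br)c1Br | target

**Total step count:** 3. **Longest linear sequence:** 3.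

**Steps most likely to fail, with fallbacks**

Step 1. The risk is that aryllithium 2 loses LiBr or LiF to give an aryne, or that its bromines migrate before the DMF quench. The fallback sets out from 5 and comes back to the route at 7, so 4 is not needed. Compound 5 is coupled under the same SNAr conditions (K2CO3, DMAc, 100 °C, through 6) with purchased 2-bromo-6-fluorobenzaldehyde (O=Cc1c(F)cccc1Br) to give 2-bromo-6-(2,4-dibromophenoxy)benzaldehyde F1. Electrophilic aromatic bromination (Br2, AcOH, 50 °C, FeBr3 cat. if slow) then puts the missing bromine para to the ether oxygen on ring A, which is also meta to the formyl group, and gives 7. Ring B should be slower because its only free ortho position is meta to two bromines.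

Step 2. The risk is that phenolate 6, a weak and ortho-hindered nucleophile, needs forcing conditions that also displace the 2-bromide or degrade the aldehyde. The fallback sets out from 4 and comes back at 7. Compound 4 is treated with the unhindered, more nucleophilic NaOPh (DMF, 60 °C) to give 2,3-dibromo-6-phenoxybenzaldehyde F2. Br2 (2.1 equiv, AcOH, rt → 50 °C) then brominates the electron-rich ring B, first para to give 2,3-dibromo-6-(4-bromophenoxy)benzaldehyde F3 (not isolated) and then ortho to give 7. Ring A, deactivated by CHO and two bromines, should stay untouched.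

Step 3. The risk is hydride migration to the benzoic acid, or sluggish oxidation of the hindered, electron-poor aldehyde. The fallback sets out from 7 and comes back at 9. MeMgBr (THF, 0 °C) gives racemic 1-[2,3-dibromo-6-(2,4-dibromophenoxy)phenyl]ethan-1-ol F4. Dess–Martin periodinane (CH2Cl2, rt) oxidises it to 1-[2,3-dibromo-6-(2,4-dibromophenoxy)phenyl]ethan-1-one F5. Baeyer–Villiger oxidation of this ketone (mCPBA, CF3CO2H, CH2Cl2) has no hydrogen that can migrate, and aryl migrates in preference to methyl, giving 2,3-dibromo-6-(2,4-dibromophenoxy)phenyl acetate F6. Methanolysis (MeOH, HCl cat.) then gives 9.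

**Further compounds**
F1 | step 1 | 2-bromo-6-(2,4-dibromophenoxy)benzaldehyde | O=Cc1c(Oc2ccc(Br)cc2Br)cccc1Br
F2 | step 2 | 2,3-dibromo-6-phenoxybenzaldehyde | O=Cc1c(Oc2ccccc2)ccc(Br)c1Br
F3 | step 2 | 2,3-dibromo-6-(4-bromophenoxy)benzaldehyde | O=Cc1c(Oc2ccc(Br)cc2)ccc(Br)c1Br
F4 | step 3 | 1-[2,3-dibromo-6-(2,4-dibromophenoxy)phenyl]ethan-1-ol (racemic) | CC(O)c1c(Oc2ccc(Br)cc2Br)ccc(Br)c1Br
F5 | step 3 | 1-[2,3-dibromo-6-(2,4-dibromophenoxy)phenyl]ethan-1-one | CC(=O)c1c(Oc2ccc(Br)cc2Br)ccc(Br)c1Br
F6 | step 3 | 2,3-dibromo-6-(2,4-dibromophenoxy)phenyl acetate | CC(=O)Oc1c(Oc2ccc(Br)cc2Br)ccc(Br)c1Br
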